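**Plan**

- Retrosynthesis: after the two O-protecting groups, ring C is cut at C2–C3 (carbenoid C–H insertion) to an α-diazoketone whose diazo carbon derives from an acetyl methyl group. The O1–C2 ether bond is cut next (Mitsunobu) to the ring-A acetophenone and a ring-B benzyl alcohol. The aryl–geranyl bond is cut last, to an aryl bromide and geranyl bromide.
- Enabling feature: C2 is both benzylic to ring B and bonded to the ring oxygen O1. When ring B hangs as a benzyl ether on the A-ring oxygen, its two C2–H bonds are the most hydridic in the molecule and lie six atoms from a carbene at C3 beside the C4 ketone.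
- Forward: ring B is geranylated at C2', joined to ring A through O1, the acetyl group is converted into the diazoketone, and ring C is closed last by forming C2–C3. Rings A and B are purchased.
- Stereochemistry: C2 is the only stereocentre and is set in the ring closure by the chiral dirhodium catalyst, which selects one of the two enantiotopic benzylic hydrogens. The 2E alkene comes in unchanged with geranyl bromide.

Key step: step 7

The catalyst Rh2(PTTL)4 is used as the enantiomer that delivers the (2S) product. The sense of induction on this substrate is not known beforehand, so that enantiomer is chosen by trial.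

In the names below, "geranyl" means (2E)-3,7-dimethylocta-2,6-dien-1-yl.

**Step 1**
Reactants: 1 2-bromo-3-hydroxy-4-methoxybenzaldehyde (2-bromoisovanillin)
Product: 2 2-bromo-4-methoxy-3-(methoxymethoxy)benzaldehyde
Conditions: MOMCl, i-Pr2NEt, CH2Cl2, 0 °C → rt
Reagents that add atoms: chloromethyl methyl ether, COCCl
Why: O-alkylation of the phenol with the reactive chloromethyl ether (MOM protection) leaves the aldehyde and the aryl bromide untouched and gives an acetal that withstands the organolithium, hydride, enolate and carbenoid steps that follow.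

**Step 2**
Reactants: 2 2-bromo-4-methoxy-3-(methoxymethoxy)benzaldehyde
Product: 3 [2-bromo-4-methoxy-3-(methoxymethoxy)phenyl]methanol
Conditions: NaBH4, MeOH, 0 °C
Reagents that add atoms: none
Why: Borohydride reduction of the aldehyde gives the benzylic alcohol without touching the aryl bromide or the MOM acetal.

**Step 3**
Reactants: 3 [2-bromo-4-methoxy-3-(methoxymethoxy)phenyl]methanol; 4 geranyl bromide
Product: 7 [2-geranyl-4-methoxy-3-(methoxymethoxy)phenyl]methanol, via aryllithium lithium alkoxide 5 (not isolated), via arylcopper lithium alkoxide 6 (not isolated)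
Conditions: n-BuLi (2.2 equiv), THF, −78 °C; CuBr·SMe2 (1.1 equiv), −78 → −40 °C; 4, −40 → 0 °C; aq NH4Cl
Reagents that add atoms: n-butyllithium, [Li]CCCC (Li held only in 5 and 6); copper(I) bromide–dimethyl sulfide, [Cu]Br.CSC (Cu held only in 6)
Why: Deprotonation of the alcohol followed by bromine–lithium exchange places the metal only at the former C–Br carbon (stabilised by the flanking OMOM and CH2OLi groups), and after transmetalation to copper the aryl group displaces bromide from geranyl bromide at the unhindered primary carbon (copper-mediated SN2 allylic substitution), which keeps the 2E geometry.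

**Step 4**
Reactants: 7 [2-geranyl-4-methoxy-3-(methoxymethoxy)phenyl]methanol; 8 1-(2,6-dihydroxy-4-methoxyphenyl)ethanone (1.5 equiv)
Product: 9 1-[2-{[2-geranyl-4-methoxy-3-(methoxymethoxy)phenyl]methoxy}-6-hydroxy-4-methoxyphenyl]ethanone
Conditions: PPh3, DIAD, THF, 0 °C → rt
Reagents that add atoms: none
Why: Mitsunobu etherification joins the primary benzylic alcohol to one of the two equivalent phenols of 8 under neutral conditions, so no ionisable p-methoxybenzylic halide next to the geranyl alkene is needed, and the second phenol stays free because it becomes locked in a hydrogen bond to the ketone once the first is alkylated.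

**Step 5**
Reactants: 9 1-[2-{[2-geranyl-4-methoxy-3-(methoxymethoxy)phenyl]methoxy}-6-hydroxy-4-methoxyphenyl]ethanone
Product: 10 1-[2-{[2-geranyl-4-methoxy-3-(methoxymethoxy)phenyl]methoxy}-4-methoxy-6-(triisopropylsilyloxy)phenyl]ethanone
Conditions: TIPSCl, imidazole, DMAP (cat.), DMF, rt → 40 °C
Reagents that add atoms: chlorotriisopropylsilane, CC(C)[Si](Cl)(C(C)C)C(C)C
Why: Imidazole-mediated silylation of the chelated phenol gives a bulky aryl silyl ether that has no C–H on the atom bound to oxygen (so it cannot compete in the later insertion), is slow to migrate to an enolate, and masks the phenol that would otherwise trap the carbenoid by O–H insertion.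

**Step 6**
Reactants: 10 1-[2-{[2-geranyl-4-methoxy-3-(methoxymethoxy)phenyl]methoxy}-4-methoxy-6-(triisopropylsilyloxy)phenyl]ethanone
Product: 13 2-diazo-1-[2-{[2-geranyl-4-methoxy-3-(methoxymethoxy)phenyl]methoxy}-4-methoxy-6-(triisopropylsilyloxy)phenyl]ethanone, via lithium enolate 11 (not isolated), via trifluoroacetyl ketone 12 (not isolated)
Conditions: LiHMDS (1.1 equiv), THF, −78 °C; CF3CO2CH2CF3, −78 °C; aq NH4Cl work-up; crude 12, p-ABSA, Et3N, H2O (1 equiv), MeCN, rt
Reagents that add atoms: 4-acetamidobenzenesulfonyl azide, CC(=O)Nc1ccc(cc1)S(=O)(=O)N=[N+]=[N-] (the two diazo nitrogens of 13); 2,2,2-trifluoroethyl trifluoroacetate, FC(F)(F)COC(=O)C(F)(F)F (CF3CO held only in 12); lithium hexamethyldisilazide, [Li]N([Si](C)(C)C)[Si](C)(C)C (Li held only in 11)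
Why: The kinetic lithium enolate of the methyl ketone is C-trifluoroacetylated (Claisen-type acylation) and the resulting 1,3-dicarbonyl undergoes Regitz diazo transfer with loss of the trifluoroacetyl group (detrifluoroacetylative diazo transfer), the standard route from a methyl ketone to a terminal α-diazoketone.

**Step 7**
Reactants: 13 2-diazo-1-[2-{[2-geranyl-4-methoxy-3-(methoxymethoxy)phenyl]methoxy}-4-methoxy-6-(triisopropylsilyloxy)phenyl]ethanone
Product: 14 (2S)-2-[2-geranyl-4-methoxy-3-(methoxymethoxy)phenyl]-7-methoxy-5-(triisopropylsilyloxy)chroman-4-one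
Conditions: Rh2(PTTL)4 (2 mol %, antipode that gives the 2S configuration), toluene, 4 Å MS, 0 °C, slow addition of 13 (final 0.01 M)
Reagents that add atoms: none
Why: The dirhodium catalyst expels N2 from 13 to give an electrophilic carbenoid at C3, which inserts into one of the two enantiotopic benzylic O–CH2 hydrogens through a concerted, asynchronous three-centre transition state (hydride shift towards the carbene carbon as the C2–C3 bond forms and the catalyst is released). The closest known reaction type is the Rh(II)-carboxylate-catalysed intramolecular C–H insertion of 2-alkoxyaryl α-diazoketones that gives chroman-4-ones. Ring C closes as a 1,6-insertion: the carbene carbon and the C–H carbon are the ends of the six-atom chain C3–C4–C4a–C8a–O1–C2, and the aryl ketone unit holds them in a six-membered cyclic transition state. C2 is the only new stereocentre and is set by the chiral pocket of the four N-phthaloyl-tert-leucinate ligands, which differentiates the two benzylic hydrogens; there is no substrate stereocentre to interfere. The step needs C–H insertion to win over attack of the carbenoid on the ether oxygen (five-membered oxonium ylide, then 1,2-benzyl shift to a 2-benzylbenzofuran-3-one), and this is secured by the strongly hydridic C–H (α to oxygen and p-methoxybenzylic), by the low basicity of an aryl ether oxygen conjugated to the acyl-bearing ring, and by slow addition at high dilution. The triisopropylsilyl ether on the other ortho oxygen has no C–H on the atom bound to oxygen and shields that oxygen, while the geranyl alkenes and the MOM acetal C–H could be reached only through rings of ten or more atoms.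

**Step 8**
Reactants: 14 (2S)-2-[2-geranyl-4-methoxy-3-(methoxymethoxy)phenyl]-7-methoxy-5-(triisopropylsilyloxy)chroman-4-one
Product: 15 (2S)-2-[2-geranyl-4-methoxy-3-(methoxymethoxy)phenyl]-5-hydroxy-7-methoxychroman-4-one
Conditions: TBAF, AcOH (1:1.2), THF, 0 °C
Reagents that add atoms: none
Why: Fluoride-mediated desilylation of the aryl silyl ether is run with acetic acid as buffer so that no free phenoxide or C3 enolate builds up, which would open ring C by retro-oxa-Michael reaction and racemise C2.

**Step 9**
Reactants: 15 (2S)-2-[2-geranyl-4-methoxy-3-(methoxymethoxy)phenyl]-5-hydroxy-7-methoxychroman-4-one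
Product: 16 (2S)-2-(2-geranyl-3-hydroxy-4-methoxyphenyl)-5-hydroxy-7-methoxychroman-4-one (CNP0130331.1)
Conditions: HCl (2 M in MeOH), MeOH–THF, rt → 40 °C
Reagents that add atoms: none
Why: Acid-catalysed methanolysis of the MOM acetal frees the 3'-phenol under conditions dilute and cool enough that the trisubstituted alkenes are not protonated and the C2–O1 bond, which racemises mainly under base, is not ionised.

**Compound list**

1 | 2-bromo-3-hydroxy-4-methoxybenzaldehyde (2-bromoisovanillin) | COc1ccc(C=O)c(Br)c1O | starting material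
2 | 2-bromo-4-methoxy-3-(methoxymethoxy)benzaldehyde | COCOc1c(OC)ccc(C=O)c1Br | intermediate
3 | [2-bromo-4-methoxy-3-(methoxymethoxy)phenyl]methanol | COCOc1c(OC)ccc(CO)c1Br | intermediate
4 | geranyl bromide, (2E)-1-bromo-3,7-dimethylocta-2,6-diene | BrC/C=C(\C)CCC=C(C)C | starting material
5 | lithium [2-lithio-4-methoxy-3-(methoxymethoxy)phenyl]methanolate | [Li]OCc1ccc(OC)c(OCOC)c1[Li] | intermediate
6 | lithium [2-cuprio-4-methoxy-3-(methoxymethoxy)phenyl]methanolate (arylcopper(I)) | [Li]OCc1ccc(OC)c(OCOC)c1[Cu] | intermediate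
7 | [2-geranyl-4-methoxy-3-(methoxymethoxy)phenyl]methanol | OCc1ccc(OC)c(OCOC)c1C/C=C(\C)CCC=C(C)C | intermediate
8 | 1-(2,6-dihydroxy-4-methoxyphenyl)ethanone | CC(=O)c1c(O)cc(OC)cc1O | starting material
9 | 1-[2-{[2-geranyl-4-methoxy-3-(methoxymethoxy)phenyl]methoxy}-6-hydroxy-4-methoxyphenyl]ethanone | CC(=O)c1c(O)cc(OC)cc1OCc1ccc(OC)c(OCOC)c1C/C=C(\C)CCC=C(C)C | intermediate
10 | 1-[2-{[2-geranyl-4-methoxy-3-(methoxymethoxy)phenyl]methoxy}-4-methoxy-6-(triisopropylsilyloxy)phenyl]ethanone | CC(=O)c1c(O[Si](C(C)C)(C(C)C)C(C)C)cc(OC)cc1OCc1ccc(OC)c(OCOC)c1C/C=C(\C)CCC=C(C)C | intermediate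
11 | lithium enolate of 10 | [Li]OC(=C)c1c(O[Si](C(C)C)(C(C)C)C(C)C)cc(OC)cc1OCc1ccc(OC)c(OCOC)c1C/C=C(\C)CCC=C(C)C | intermediate
12 | 4,4,4-trifluoro-1-[2-{[2-geranyl-4-methoxy-3-(methoxymethoxy)phenyl]methoxy}-4-methoxy-6-(triisopropylsilyloxy)phenyl]butane-1,3-dione | O=C(CC(=O)C(F)(F)F)c1c(O[Si](C(C)C)(C(C)C)C(C)C)cc(OC)cc1OCc1ccc(OC)c(OCOC)c1C/C=C(\C)CCC=C(C)C | intermediate
13 | 2-diazo-1-[2-{[2-geranyl-4-methoxy-3-(methoxymethoxy)phenyl]methoxy}-4-methoxy-6-(triisopropylsilyloxy)phenyl]ethanone | [N-]=[N+]=CC(=O)c1c(O[Si](C(C)C)(C(C)C)C(C)C)cc(OC)cc1OCc1ccc(OC)c(OCOC)c1C/C=C(\C)CCC=C(C)C | intermediate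
14 | (2S)-2-[2-geranyl-4-methoxy-3-(methoxymethoxy)phenyl]-7-methoxy-5-(triisopropylsilyloxy)chroman-4-one | COc1cc(O[Si](C(C)C)(C(C)C)C(C)C)c2c(c1)O[C@H](c1ccc(OC)c(OCOC)c1C/C=C(\C)CCC=C(C)C)CC2=O | intermediate
15 | (2S)-2-[2-geranyl-4-methoxy-3-(methoxymethoxy)phenyl]-5-hydroxy-7-methoxychroman-4-one | COc1cc(O)c2c(c1)O[C@H](c1ccc(OC)c(OCOC)c1C/C=C(\C)CCC=C(C)C)CC2=O | intermediate
16 | (2S)-2-(2-geranyl-3-hydroxy-4-methoxyphenyl)-5-hydroxy-7-methoxychroman-4-one (CNP0130331.1) | COc1cc(O)c2c(c1)O[C@H](c1ccc(OC)c(O)c1C/C=C(\C)CCC=C(C)C)CC2=O | target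

**Step count**

Total steps: 9. Longest linear sequence: 9 steps (1 → 16); 4 and 8 are purchased.

**Steps most likely to fail**

Step 7. The carbenoid may be diverted to the ether oxygen (oxonium ylide formation and benzyl 1,2-shift), or the catalyst may discriminate poorly between the two benzylic hydrogens, giving low enantiomeric purity. The fallback builds ring C by oxa-Michael addition and takes the configuration from a separation; it sets out from 7 and 8 and returns at 16. Alcohol 7 is oxidised with MnO2 (CH2Cl2, rt) to 2-geranyl-4-methoxy-3-(methoxymethoxy)benzaldehyde F1. Acetophenone 8 is mono-protected (MOMCl, i-Pr2NEt, CH2Cl2) to 1-[2-hydroxy-4-methoxy-6-(methoxymethoxy)phenyl]ethanone F2. Claisen–Schmidt condensation of F1 with F2 (KOH, EtOH, rt) should give the (E)-2'-hydroxychalcone F3. Sodium acetate in refluxing ethanol then closes ring C through O1–C2 to the racemic bis-MOM flavanone F4. Methanolic HCl removes both acetals to give the racemic flavanone F5. Preparative HPLC on a polysaccharide chiral stationary phase separates 16 from the (2R)-enantiomer F6.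

Step 3. The bromine–lithium exchange on the alkoxide may be incomplete or the dianion may be protonated, and the copper intermediate may attack the tertiary allylic carbon (allylic transposition) or leave the alkoxide to be O-alkylated. The fallback reverses the roles of the partners, using the aryl bromide as electrophile and an allyl metal as nucleophile; it sets out from 3 and 4 and returns at 7. Geranyl bromide 4 is treated with Bu3SnLi (THF, −78 °C) to give tributyl(geranyl)stannane F7. Stille coupling of F7 with 3 (Pd2(dba)3, P(t-Bu)3, CsF, dioxane, 80–100 °C) should join the aryl carbon to the primary allylic carbon and give 7 directly, the free alcohol being tolerated.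

Step 6. The silyl group may migrate from the phenolic oxygen to the neighbouring enolate oxygen, or C-acylation of the enolate beside two ortho substituents may be sluggish. The fallback avoids any enolate; it sets out from 10 and returns at 13. Heating 10 with N,N-dimethylformamide dimethyl acetal (toluene, 100 °C) should give the enaminone (2E)-3-(dimethylamino)-1-[2-{[2-geranyl-4-methoxy-3-(methoxymethoxy)phenyl]methoxy}-4-methoxy-6-(triisopropylsilyloxy)phenyl]prop-2-en-1-one F8. Diazo transfer to F8 with tosyl azide (MeCN, rt) proceeds by cycloaddition to the enamine double bond and fragmentation of the triazoline, giving 13.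

**Further compounds**

F1 | step 7 | 2-geranyl-4-methoxy-3-(methoxymethoxy)benzaldehyde | O=Cc1ccc(OC)c(OCOC)c1C/C=C(\C)CCC=C(C)C
F2 | step 7 | 1-[2-hydroxy-4-methoxy-6-(methoxymethoxy)phenyl]ethanone | CC(=O)c1c(O)cc(OC)cc1OCOC
F3 | step 7 | (2E)-3-[2-geranyl-4-methoxy-3-(methoxymethoxy)phenyl]-1-[2-hydroxy-4-methoxy-6-(methoxymethoxy)phenyl]prop-2-en-1-one | COCOc1cc(OC)cc(O)c1C(=O)/C=C/c1ccc(OC)c(OCOC)c1C/C=C(\C)CCC=C(C)C
F4 | step 7 | racemic 2-[2-geranyl-4-methoxy-3-(methoxymethoxy)phenyl]-7-methoxy-5-(methoxymethoxy)chroman-4-one | COCOc1cc(OC)cc2OC(CC(=O)c12)c1ccc(OC)c(OCOC)c1C/C=C(\C)CCC=C(C)C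
F5 | step 7 | racemic 2-(2-geranyl-3-hydroxy-4-methoxyphenyl)-5-hydroxy-7-methoxychroman-4-one | COc1cc(O)c2c(c1)OC(c1ccc(OC)c(O)c1C/C=C(\C)CCC=C(C)C)CC2=O
F6 | step 7 | (2R)-2-(2-geranyl-3-hydroxy-4-methoxyphenyl)-5-hydroxy-7-methoxychroman-4-one | COc1cc(O)c2c(c1)O[C@@H](c1ccc(OC)c(O)c1C/C=C(\C)CCC=C(C)C)CC2=O
F7 | step 3 | tributyl(geranyl)stannane | CCCC[Sn](CCCC)(CCCC)C/C=C(\C)CCC=C(C)C
F8 | step 6 | (2E)-3-(dimethylamino)-1-[2-{[2-geranyl-4-methoxy-3-(methoxymethoxy)phenyl]methoxy}-4-methoxy-6-(triisopropylsilyloxy)phenyl]prop-2-en-1-one | CN(C)/C=C/C(=O)c1c(O[Si](C(C)C)(C(C)C)C(C)C)cc(OC)cc1OCc1ccc(OC)c(OCOC)c1C/C=C(\C)CCC=C(C)C
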